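Ring A is disconnected at C1–C10 and C4–C5 as a [4+2] union. The C1–C4 unit, with its oxygen at C2 and the gem-dimethyl group at C4, is the silyl dienol ether of mesityl oxide. C5=C10 is the double bond of a ring B cyclohexenone whose C6 carbonyl activates it and whose C9 side-chain stereocenter directs the approach. One Lewis-acid-promoted Diels–Alder reaction therefore closes ring A and creates both quaternary carbons (C4, C10) and the C5/C10 ring fusion. The C6 carbonyl then serves to introduce the C8 methyl and the C7=C8 double bond before it is removed reductively.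

Key step: step 7

Remark: labdane numbering (C-1 to C-20) is used for ring and side-chain positions of all intermediates; half-ester 1 is assumed to be a commercial chiral building block.

Step 1
Reactants: 1 methyl hydrogen (R)-3-methylglutarate
Product: 3 (S)-4-methyltetrahydro-2H-pyran-2-one, via hydroxy acid 2 (not isolated)
Conditions: LiBH4 (2.5 equiv), THF, 0 °C to rt; then 2 M HCl, rt
Reagents that add atoms: none
Why: LiBH4 should reduce the methyl ester while the lithium carboxylate formed in the flask stays inert, and acidification should lactonise the hydroxy acid to the six-membered lactone (chemoselective ester reduction, lactonisation), the stereocenter not being involved.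

Step 2
Reactants: 3 (S)-4-methyltetrahydro-2H-pyran-2-one
Product: 4 methyl (R)-5-iodo-3-methylpentanoate
Conditions: TMSI (1.3 equiv), CH2Cl2, rt; then MeOH, rt
Reagents that add atoms: iodotrimethylsilane C[Si](C)(C)I; methanol CO
Why: Silylation of the lactone carbonyl should activate the O–CH2 carbon for SN2 attack by iodide, and methanol should then turn the silyl ester into the methyl ester (lactone opening with iodotrimethylsilane).

Step 3
Reactants: 4 methyl (R)-5-iodo-3-methylpentanoate; 5 (Z)-1-bromo-2-ethoxyethene
Product: 8 methyl (S)-3-methyl-7-oxoheptanoate, via alkylzinc iodide 6 (not isolated), via enol ether 7 (not isolated)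
Conditions: Zn dust, LiCl, THF, 40 °C; then 5, Pd(OAc)2 (2 mol %), SPhos (4 mol %), THF, rt; then 1 M HCl, THF, rt
Reagents that add atoms: none
Why: LiCl-assisted zinc insertion into the primary iodide tolerates the ester, the alkylzinc should couple with the alkenyl bromide under palladium catalysis (Negishi coupling), and mild acid hydrolysis of the enol ether should release the aldehyde two carbons longer.

Step 4
Reactants: 8 methyl (S)-3-methyl-7-oxoheptanoate; 9 methyl vinyl ketone
Product: 11 methyl (S)-3-methyl-5-[(R)-4-oxocyclohex-2-en-1-yl]pentanoate, via keto aldehyde 10 (not isolated)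
Conditions: (S)-2-(methoxydiphenylmethyl)pyrrolidine (5 mol %), ethyl 3,4-dihydroxybenzoate (20 mol %), 9 (1.5 equiv), neat, 4 °C; then p-TsOH·H2O (10 mol %), toluene, 60 °C
Reagents that add atoms: none
Why: In this organocatalytic Michael addition/aldol condensation (a Robinson-type annulation) the (S)-diarylprolinol ether shields one face of the aldehyde enamine, so that addition to methyl vinyl ketone should set C-9 as R by the usual steric-shielding model, and acid-catalysed 6-enolexo aldol condensation should then close ring B without touching that center.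

Step 5
Reactants: 11 methyl (S)-3-methyl-5-[(R)-4-oxocyclohex-2-en-1-yl]pentanoate
Product: 13 methyl (S)-3-methyl-5-[(R)-2-methyl-4-oxocyclohex-2-en-1-yl]pentanoate, via silyl enol ether 12 (not isolated)
Conditions: Me2CuLi (1.5 equiv), TMSCl, THF, −78 °C; then Pd(OAc)2 (1.1 equiv), MeCN, rt
Reagents that add atoms: lithium dimethylcuprate [Li+].C[Cu-]C
Why: The Gilman reagent should add to C-10 anti to the neighbouring side chain with TMSCl trapping the enolate regiospecifically, and Saegusa–Ito oxidation should re-form the C5=C10 double bond now carrying the C-10 methyl, which erases the transient C-10 stereocenter (conjugate addition/Saegusa–Ito oxidation).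

Step 6
Reactants: 14 mesityl oxide
Product: 15 tert-butyldimethyl[(4-methylpenta-1,3-dien-2-yl)oxy]silane
Conditions: LiN(iPr)2, THF, −78 °C; then TBSCl, DMPU, −78 °C to rt
Reagents that add atoms: tert-butyldimethylsilyl chloride CC(C)(C)[Si](C)(C)Cl
Why: The amide base should remove a proton from the α'-methyl group under kinetic control to give the cross-conjugated enolate, which is silylated on oxygen (kinetic silyl dienol ether formation).

Step 7
Reactants: 13 methyl (S)-3-methyl-5-[(R)-2-methyl-4-oxocyclohex-2-en-1-yl]pentanoate; 15 tert-butyldimethyl[(4-methylpenta-1,3-dien-2-yl)oxy]silane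
Product: 18 trans-fused 2,6-dione ester (methyl 2,6-dioxo-17-norlabdan-15-oate of the target series), via silyl enol ether cycloadduct 16 (not isolated), via cis-fused dione 17 (not isolated)
Conditions: AlBr3/AlMe3 (10:1, 2.5 equiv), toluene/CH2Cl2, −5 °C; then 1 M HCl, THF, rt; then NaOMe (0.2 equiv), MeOH, rt
Reagents that add atoms: none
Why: The mixed Lewis acid binds the C-6 carbonyl of 13, and the electron-rich diene 15 should add across C5=C10 in a strongly asynchronous [4+2] cycloaddition (C1–C10 bond leading, C4–C5 bond following) to give silyl enol ether 16, which aqueous acid hydrolyses to dione 17. The closest known reaction type is the AlBr3/AlMe3-promoted Diels–Alder reaction of hindered 2-silyloxydienes with β-substituted cyclohexenones, which was developed for cyclohexenes with quaternary carbons at the new ring bonds. Ring A is closed as an intermolecular [4+2] cycloaddition (in the stepwise limit the second bond forms by a 6-endo-trig Michael closure). C-10 is set by approach of the diene anti to the C-9 side chain, which A(1,2) strain with the C-10 methyl holds pseudoaxial on one face of the enone; C-5 is first formed cis (suprafacial addition) and is then equilibrated by NaOMe through the C-6 enolate to the more stable trans ring fusion. The step needs regioselectivity, secured because the siloxy group makes C-1 the nucleophilic terminus of the diene while C-10 is the electrophilic β-carbon of the enone, and facial selectivity, secured by the single ring stereocenter at C-9 next to C-10.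

Step 8
Reactants: 18 trans-fused 2,6-dione ester
Product: 19 methyl 2,6-dioxo-17-norlabd-7-en-15-oate
Conditions: IBX (2.2 equiv), DMSO/fluorobenzene, 75 °C
Reagents that add atoms: none
Why: IBX dehydrogenates ketones through their enols by single-electron transfer, and only the C-6 ketone can be desaturated (to C7=C8) because every other β-position (C-4 and C-10) is quaternary (IBX α,β-dehydrogenation).

Step 9
Reactants: 19 methyl 2,6-dioxo-17-norlabd-7-en-15-oate
Product: 21 methyl 2,6-dioxolabd-7-en-15-oate, via silyl enol ether 20 (not isolated)
Conditions: Me2CuLi (1.5 equiv), TMSCl, THF, −78 °C; then Pd(OAc)2 (1.1 equiv), MeCN, rt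
Reagents that add atoms: lithium dimethylcuprate [Li+].C[Cu-]C
Why: At −78 °C the Gilman reagent should add to C-8 of the enone much faster than to the saturated C-2 ketone or the ester, TMSCl traps the C-6 enolate, and Saegusa–Ito oxidation should give the 8-methyl enone, erasing the C-8 stereocenter formed on addition (conjugate addition/Saegusa–Ito oxidation).

Step 10
Reactants: 21 methyl 2,6-dioxolabd-7-en-15-oate
Product: 22 (2R,5R,9R,10R,13S)-labd-7-ene-2,15-diol
Conditions: LiAlH4/AlCl3 (1:3), Et2O, 0 °C to reflux; then acetone (slight excess over residual hydride), reflux; H2O, aq. NaOH work-up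
Reagents that add atoms: none
Why: The mixed hydride should reduce the ester to the primary alcohol, convert the enone through its allylic aluminium alkoxide and allyl cation into the alkene with hydride delivered to the less substituted terminus C-6 (as in the reduction of steroidal 4-en-3-ones to 4-enes), and reduce the C-2 ketone, whose alkoxyaluminium dichloride equilibrates in the presence of a little ketone (Eliel-type hydride-transfer equilibration) to the equatorial alcohol anti to the C-10 methyl, since the axial epimer is 1,3-diaxial to both the C-10 and the axial C-4 methyl groups.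

Step 11
Reactants: 22 (2R,5R,9R,10R,13S)-labd-7-ene-2,15-diol
Product: 23 (2R,5R,9R,10R,13S)-labd-7-ene-2,15-diyl diacetate
Conditions: Ac2O, pyridine, DMAP (cat.), CH2Cl2, rt
Reagents that add atoms: acetic anhydride CC(=O)OC(C)=O
Why: Both hydroxyl groups should be acylated under nucleophilic catalysis (DMAP-catalysed acetylation) with retention at C-2.

Compound list
1 | methyl hydrogen (R)-3-methylglutarate [(R)-5-methoxy-3-methyl-5-oxopentanoic acid] | OC(=O)C[C@@H](C)CC(=O)OC | starting material
2 | (S)-5-hydroxy-3-methylpentanoic acid (lithium salt in the flask) | OC(=O)C[C@@H](C)CCO | intermediate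
3 | (S)-4-methyltetrahydro-2H-pyran-2-one | O=C1C[C@@H](C)CCO1 | intermediate
4 | methyl (R)-5-iodo-3-methylpentanoate | COC(=O)C[C@@H](C)CCI | intermediate
5 | (Z)-1-bromo-2-ethoxyethene | Br/C=C\OCC | starting material
6 | (R)-(5-methoxy-3-methyl-5-oxopentyl)zinc iodide | COC(=O)C[C@@H](C)CC[Zn]I | intermediate
7 | methyl (S,Z)-7-ethoxy-3-methylhept-6-enoate | COC(=O)C[C@@H](C)CC/C=C\OCC | intermediate
8 | methyl (S)-3-methyl-7-oxoheptanoate | COC(=O)C[C@@H](C)CCCC=O | intermediate
9 | methyl vinyl ketone (but-3-en-2-one) | CC(=O)C=C | starting material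
10 | methyl (3S,6R)-6-formyl-3-methyl-9-oxodecanoate | COC(=O)C[C@@H](C)CC[C@@H](C=O)CCC(C)=O | intermediate
11 | methyl (S)-3-methyl-5-[(R)-4-oxocyclohex-2-en-1-yl]pentanoate | COC(=O)C[C@@H](C)CC[C@H]1C=CC(=O)CC1 | intermediate
12 | methyl (S)-3-methyl-5-[trans-2-methyl-4-(trimethylsilyloxy)cyclohex-3-en-1-yl]pentanoate (ring methyl anti to the chain, chain-bearing carbon as in 11) | COC(=O)C[C@@H](C)CC[C@H]1[C@H](C)C=C(O[Si](C)(C)C)CC1 | intermediate
13 | methyl (S)-3-methyl-5-[(R)-2-methyl-4-oxocyclohex-2-en-1-yl]pentanoate | COC(=O)C[C@@H](C)CC[C@H]1C(C)=CC(=O)CC1 | intermediate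
14 | mesityl oxide (4-methylpent-3-en-2-one) | CC(=O)C=C(C)C | starting material
15 | tert-butyldimethyl[(4-methylpenta-1,3-dien-2-yl)oxy]silane | C=C(O[Si](C)(C)C(C)(C)C)C=C(C)C | intermediate
16 | cis-fused cycloadduct: methyl 2-(tert-butyldimethylsilyloxy)-6-oxo-17-norlabd-2-en-15-oate, H-5 syn to the C-10 methyl, C-9 side chain syn to the C-10 methyl, 13S | COC(=O)C[C@@H](C)CC[C@@H]1CCC(=O)[C@H]2C(C)(C)C=C(O[Si](C)(C)C(C)(C)C)C[C@@]12C | intermediate
17 | cis-fused dione: methyl 2,6-dioxo-17-norlabdan-15-oate, 5-epimer (H-5 syn to the C-10 methyl) | COC(=O)C[C@@H](C)CC[C@@H]1CCC(=O)[C@H]2C(C)(C)CC(=O)C[C@@]12C | intermediate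
18 | trans-fused dione: methyl 2,6-dioxo-17-norlabdan-15-oate (H-5 anti and C-9 side chain syn to the C-10 methyl, 13S, ring configuration as in 23) | COC(=O)C[C@@H](C)CC[C@@H]1CCC(=O)[C@@H]2C(C)(C)CC(=O)C[C@@]12C | intermediate
19 | methyl 2,6-dioxo-17-norlabd-7-en-15-oate (configuration as in 18) | COC(=O)C[C@@H](C)CC[C@@H]1C=CC(=O)[C@@H]2C(C)(C)CC(=O)C[C@@]12C | intermediate
20 | methyl 2-oxo-6-(trimethylsilyloxy)labd-6-en-15-oate (C-8 methyl of either configuration) | COC(=O)C[C@@H](C)CC[C@@H]1C(C)C=C(O[Si](C)(C)C)[C@@H]2C(C)(C)CC(=O)C[C@@]12C | intermediate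
21 | methyl 2,6-dioxolabd-7-en-15-oate (configuration as in 18) | COC(=O)C[C@@H](C)CC[C@@H]1C(C)=CC(=O)[C@@H]2C(C)(C)CC(=O)C[C@@]12C | intermediate
22 | (2R,5R,9R,10R,13S)-labd-7-ene-2,15-diol (2-OH equatorial, anti to the C-10 methyl) | OCC[C@@H](C)CC[C@@H]1C(C)=CC[C@@H]2C(C)(C)C[C@@H](O)C[C@@]12C | intermediate
23 | (2R,5R,9R,10R,13S)-labd-7-ene-2,15-diyl diacetate | CC(=O)OCC[C@@H](C)CC[C@@H]1C(C)=CC[C@@H]2C(C)(C)C[C@@H](OC(C)=O)C[C@@]12C | target

Total step count: 11. Longest linear sequence: 10 steps (steps 1–5 and 7–11).

Steps most likely to fail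

1. Step 7. The cycloaddition may stall because two quaternary carbons are formed next to C-5, the diene may be desilylated or polymerised by the Lewis acid, and facial discrimination may be incomplete. Fallback (from 13 and 15, back to 18): the two bonds are made one after the other. A TiCl4-mediated Mukaiyama–Michael addition (CH2Cl2, −78 °C) would form only the C1–C10 bond and give, after aqueous work-up, the open enedione F1. KOtBu (cat.) in t-BuOH/THF would then close ring A by intramolecular Michael addition of the C-6 enolate (through C-5) to the β,β-dimethyl enone (at C-4) and equilibrate C-5, returning to 18.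

2. Step 10. Hydride may be captured at the tertiary end (C-8) of the allyl cation, the cation may lose a proton to give a diene, or equilibration at C-2 may remain incomplete. Fallback (from 21, back to 22): LiAlH4 in THF at 0 °C would give the triol F2 (1,2-reduction of the enone, C-2 alcohol mainly axial). Pyridine·SO3 followed by LiAlH4 would then replace the allylic sulfate at C-6 by hydride without allylic shift (the other sulfate esters are hydrolysed on work-up) and give the 2-epimeric diol F3. Meerwein–Ponndorf–Verley/Oppenauer equilibration (Al(OiPr)3, cat. acetone, toluene, reflux) would convert F3 into the equatorial alcohol 22.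

3. Step 9. The cuprate may attack the C-2 ketone, or addition at C-8 next to the C-9 branch may be too slow. Fallback (from 19, back to 21): the unhindered, non-conjugated C-2 ketone would be protected selectively (ethylene glycol, PPTS, benzene, Dean–Stark) as the dioxolane F4. A copper-catalysed Grignard addition (MeMgBr, CuBr·SMe2, TMSCl, THF, −78 °C) followed by Pd(OAc)2 oxidation of the silyl enol ether would give the 8-methyl enone ketal F5. PPTS in acetone/water would remove the ketal and return to 21.

Further compounds
F1 | step 7 | methyl (S)-3-methyl-5-[2-methyl-2-(4-methyl-2-oxopent-3-en-1-yl)-4-oxocyclohexyl]pentanoate (new CH2 branch at C-10 anti to the C-9 chain, C-9 as in 13) | COC(=O)C[C@@H](C)CC[C@@H]1CCC(=O)C[C@@]1(C)CC(=O)C=C(C)C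
F2 | step 10 | labd-7-ene-2,6,15-triol (ring configuration as in 22, 2-OH axial, C-6 not defined) | OCC[C@@H](C)CC[C@@H]1C(C)=CC(O)[C@@H]2C(C)(C)C[C@H](O)C[C@@]12C
F3 | step 10 | 2-epimer of 22 (2-OH axial, syn to the C-10 methyl) | OCC[C@@H](C)CC[C@@H]1C(C)=CC[C@@H]2C(C)(C)C[C@H](O)C[C@@]12C
F4 | step 9 | C-2 ethylene ketal of 19 | COC(=O)C[C@@H](C)CC[C@@H]1C=CC(=O)[C@@H]2C(C)(C)CC3(OCCO3)C[C@@]12C
F5 | step 9 | C-2 ethylene ketal of 21 | COC(=O)C[C@@H](C)CC[C@@H]1C(C)=CC(=O)[C@@H]2C(C)(C)CC3(OCCO3)C[C@@]12C
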